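I began from amounts. As a fraction of the solid monomer charged, cedar held 1.64% of initiator, maple 3.71% and the new flask 2.50%, and I wanted to see how much monomer so small an amount puts into chains.

common to all: solid monomer 0.014 M
- cedar: transfer agent 0.14 mM; capture agent 1.4 mM; initiator 0.23 mM; run made earlier
- maple: transfer agent 0.14 mM; capture agent 1.4 mM; initiator 0.52 mM; run made earlier
- flask: transfer agent 0.140 mM; capture agent 1.40 mM; initiator 0.35 mM; time 30 min

| run | time / min | monomer in chains / % | solid monomer / % |
|---|---|---|---|
| cedar | 1.33 | 0 | 85.9 |
| cedar | 3.00 | 1.1 | 73.1 |
| cedar | 8.00 | 1.3 | 48.9 |
| cedar | 20.0 | 2.3 | 32.2 |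
| maple | 5.00 | 2.0 | 60.5 |
| maple | 10.0 | 3.4 | 42.8 |
| maple | 15.0 | 4.5 | 34.0 |
| maple | 20.0 | 4.6 | 30.7 |

(standard deviation of a reading: 0.3 percentage points)

- solid monomer is a solid; its amount is given per volume of the solution
- the analysis behind the earlier runs scatters by 0.3 percentage points, standard deviation
- at the start none of the solid monomer is in solution

- beta: doubling the amount of initiator, all else as stated
- delta: doubling the solubility of the solid monomer, all else as stated
- eta: doubling the dissolution coefficient of the solid monomer, all else as stated

1. how much monomer in chains there is at 30 min, in percent of the solid monomer charged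
2. the change that raises the amount of monomer in chains at 30 min, in percent of the solid monomer charged most ("none" if none brings more than 2 percentage points) (beta / delta / eta / none)
3. amount of monomer in chains at 30 min, in percent of the solid monomer charged, after delta

The readings gave me a ladder. The first rung was dissolving: cedar's solid monomer fell towards the 30.7% that maple reached, with a time constant of about 6.11 min. Chains rose alongside it: at 5.00 min maple's solid had gone 57.0% of its way, its chains 43.5% of theirs. Then control changed hands. Between 15.0 min and 20.0 min maple's solid lost 3.3 percentage points, while its chains gained 0.1 points, less than the scatter of 0.3 points. Maple's solid had by then given up 69.3%, far more than the 4.6% in chains, so I read initiator as the limiting reagent.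

The quantity to carry is therefore the chain yield, monomer in chains per initiator charged, both as fractions of the solid monomer charge. Cedar reads 1.40 and maple 1.24, so I took 1.32. For the flask that gives 3.30%. Doubling the initiator gives 6.60%, so I chose beta. Delta leaves the initiator charge alone, so I kept about 3.30% there too.

The forecast gave 4%, chose beta and put delta at 6%: “Beta is the likely best, though delta is close.” My 3.30% for the flask and for delta was lower than its 4% and its 6%.

The flask gave 3.14%, beta gained 3.4 points, and delta gave 3.53%.

free monomer + initiator → living end + monomer in chains (k = 30.0 M⁻¹ min⁻¹); living end + capture agent → trapped intermediate (k = 3700 M⁻¹ min⁻¹); free monomer + living end → monomer in chains + living end, rate k3*[living end]*[free monomer] (k = 190 M⁻¹ min⁻¹); solid monomer ⇌ free monomer, rate k4*(cs4 - [free monomer]) while solid is left; crystals form when [free monomer] > cs4 (solubility = 9.50 mM, k = 0.170 min⁻¹); living end + transfer agent → dead chain (kL = 190 M⁻¹ min⁻¹) The flask's chain yield came to 1.26. A neighbour flask charged with 6.29% of initiator, promised 8.29% by the carried yield, gave 8.57%. At 30.0 min the flask's initiator stood at 0.110% of its charge. Ten times the time left the flask's monomer in chains at 3.15%. The flask's free monomer moved from 67.3% to 67.9%, and its solid monomer from 29.5% to 29.0%.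

The numbers in the tables stem from a simulated flask on assumed constants.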